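Ring C of the isoflavanone is a β-aryloxy ketone: O1 and C4a are ortho neighbours on ring A, and C2–C3–C4 is an α-aryl acryloyl unit. The route therefore unites, in one pot, a ring A dianion (2-bromo-5-silyloxyphenol after double lithiation; C4a carbanion plus O1 oxygen) with the 2-arylacrylic Weinreb amide that carries the geranylated ring B. Acyl substitution forges the C4–C4a ketone bond and 6-endo oxa-Michael addition of the phenol to the resulting enone closes O1–C2, a formal [3+3] annulation that builds ring C. The enolisable C3 centre is then fixed by asymmetric transfer hydrogenation under dynamic kinetic resolution and reoxidation.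

Key step: step 6

Remarks on the chemistry:
- Isoflavanone numbering is used (O1, C2, C3, C4, C4a, C5–C8, C8a; ring B carbons primed). The target is the (3R) isomer. Geranyl = (2E)-3,7-dimethylocta-2,6-dien-1-yl; TIPS = triisopropylsilyl.
- Assumption: monosilylation of 4-bromoresorcinol (step 5) takes place at the unhindered hydroxyl para to bromine.

Step 1
Reactants: 1 4,6-dibromoresorcinol; 2 chlorotriisopropylsilane
Product: 3 1,5-dibromo-2,4-bis(triisopropylsilyloxy)benzene
Conditions: 2 (2.4 equiv), imidazole, DMF, rt to 40 °C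
Reagents that add atoms: chlorotriisopropylsilane (2), CC(C)[Si](Cl)(C(C)C)C(C)C
Why: Imidazole-promoted silyl ether formation masks both phenols as TIPS ethers, which withstand organolithium reagents and fall to fluoride at the end.

Step 2
Reactants: 3 1,5-dibromo-2,4-bis(triisopropylsilyloxy)benzene; 4 geranyl bromide
Product: 6 1-bromo-5-geranyl-2,4-bis(triisopropylsilyloxy)benzene, via aryllithium 5 (not isolated)
Conditions: n-BuLi (1.05 equiv), THF, −78 °C; CuBr·SMe2 (1.1 equiv); then 4, −78 to 0 °C
Reagents that add atoms: geranyl bromide (4), CC(C)=CCC/C(C)=C/CBr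
Why: Bromine–lithium exchange on the symmetrical dibromide should stop after one exchange at −78 °C (cold enough to prevent silyl migration), and the derived arylcopper displaces bromide at the primary carbon of geranyl bromide (SN2-type allylic substitution), so the E-alkene is carried over unchanged.

Step 3
Reactants: 6 1-bromo-5-geranyl-2,4-bis(triisopropylsilyloxy)benzene; 7 N,N'-dimethoxy-N,N'-dimethyloxamide
Product: 9 2-[5-geranyl-2,4-bis(triisopropylsilyloxy)phenyl]-N-methoxy-N-methyl-2-oxoacetamide, via aryllithium 8 (not isolated)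
Conditions: n-BuLi (1.1 equiv), THF, −78 °C; then 7 (1.5 equiv), −78 to −40 °C; AcOH quench
Reagents that add atoms: N,N'-dimethoxy-N,N'-dimethyloxamide (7), CON(C)C(=O)C(=O)N(C)OC
Why: Bromine–lithium exchange followed by acyl substitution on the oxamide, whose chelated tetrahedral adduct stops the reaction after one addition, should give the aryl α-keto amide (Weinreb ketone synthesis).

Step 4
Reactants: 9 2-[5-geranyl-2,4-bis(triisopropylsilyloxy)phenyl]-N-methoxy-N-methyl-2-oxoacetamide; 10 methyltriphenylphosphonium bromide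
Product: 11 2-[5-geranyl-2,4-bis(triisopropylsilyloxy)phenyl]-N-methoxy-N-methylprop-2-enamide
Conditions: 10, KN(SiMe3)2, THF, 0 °C; then 9, 0 °C to rt
Reagents that add atoms: methyltriphenylphosphonium bromide (10), C[P+](c1ccccc1)(c1ccccc1)c1ccccc1.[Br-]
Why: Wittig methylenation should take place at the more electrophilic aryl ketone carbonyl and leave the N-methoxy-N-methyl amide untouched, giving the 2-arylacrylamide (the C2–C3–C4 unit).

Step 5
Reactants: 12 4-bromoresorcinol; 2 chlorotriisopropylsilane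
Product: 13 2-bromo-5-(triisopropylsilyloxy)phenol
Conditions: 2 (1.0 equiv), imidazole, CH2Cl2, 0 °C
Reagents that add atoms: chlorotriisopropylsilane (2), CC(C)[Si](Cl)(C(C)C)C(C)C
Why: The bulky chlorosilane should silylate the hydroxyl remote from bromine, the one ortho to bromine being hindered and less nucleophilic (regioselective silyl ether formation).

Step 6
Reactants: 13 2-bromo-5-(triisopropylsilyloxy)phenol; 11 2-[5-geranyl-2,4-bis(triisopropylsilyloxy)phenyl]-N-methoxy-N-methylprop-2-enamide
Product: 16 racemic 3-[5-geranyl-2,4-bis(triisopropylsilyloxy)phenyl]-7-(triisopropylsilyloxy)chroman-4-one, via aryllithium dianion 14 (not isolated), via hydroxy enone 15 (not isolated)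
Conditions: 13 (1.3 equiv), n-BuLi (2.6 equiv), THF, −78 to −20 °C; then 11, −78 to 0 °C; AcOH, then Et3N, rt
Reagents that add atoms: none
Why: Deprotonation and bromine–lithium exchange turn 13 into dianion 14, whose aryl C–Li (the future C4a) adds to the amide carbonyl of 11 to give an N,O-chelated tetrahedral adduct that cannot over-add and collapses on acidification to hydroxy enone 15 (C4–C4a bond), the Weinreb ketone synthesis with ortho-lithiated phenoxides being the closest known reaction type. Triethylamine then triggers conjugate addition of the ortho phenol O1 to the terminal CH2 (C2) of the α-aryl enone (O1–C2 bond), the same oxa-Michael closure by which 2'-hydroxychalcones give flavanones and α-methylene deoxybenzoins give isoflavanones. Ring C is the only ring closed and it closes in the 6-endo-trig mode, both alkene carbons lying inside the new six-membered ring. The new stereocentre C3 arises by unselective protonation of the enol and, being benzylic and α to the ketone, is deliberately left racemic here and set in step 7. The step needs 1,2- over 1,4-addition to the acrylamide, which the hard aryllithium, the chelating N-methoxy-N-methyl amide and the low temperature should secure, while the regiochemistry on ring A is fixed by bromine standing ortho to the free hydroxyl and para to the silyloxy group.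

Step 7
Reactants: 16 racemic 3-[5-geranyl-2,4-bis(triisopropylsilyloxy)phenyl]-7-(triisopropylsilyloxy)chroman-4-one
Product: 17 (3R,4R)-3-[5-geranyl-2,4-bis(triisopropylsilyloxy)phenyl]-7-(triisopropylsilyloxy)chroman-4-ol (cis)
Conditions: RuCl[(R,R)-TsDPEN](p-cymene) (2 mol %), HCO2H/Et3N, EtOAc, 40 °C
Reagents that add atoms: none
Why: In this asymmetric transfer hydrogenation with dynamic kinetic resolution, Et3N interconverts the enantiomers of 16 through the enol while the catalyst reduces the (3R) ketone faster, hydride arriving anti to the C3 aryl group; the (R,R) ligand is expected, by its usual sense for aryl ketones, to give the (4R) carbinol and hence the cis-(3R,4R) alcohol, with the isolated geranyl alkenes untouched.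

Step 8
Reactants: 17 (3R,4R)-3-[5-geranyl-2,4-bis(triisopropylsilyloxy)phenyl]-7-(triisopropylsilyloxy)chroman-4-ol
Product: 18 (3R)-3-[5-geranyl-2,4-bis(triisopropylsilyloxy)phenyl]-7-(triisopropylsilyloxy)chroman-4-one
Conditions: Dess–Martin periodinane, pyridine, CH2Cl2, 0 °C
Reagents that add atoms: none
Why: Dess–Martin oxidation of the benzylic alcohol under pyridine-buffered, non-enolising conditions should return the ketone while C3, set in step 7, keeps its (R) configuration.

Step 9
Reactants: 18 (3R)-3-[5-geranyl-2,4-bis(triisopropylsilyloxy)phenyl]-7-(triisopropylsilyloxy)chroman-4-one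
Product: 19 (3R)-3-[5-geranyl-2,4-dihydroxyphenyl]-7-hydroxychroman-4-one (CNP0142504.1)
Conditions: Bu4NF/AcOH (1:1), THF, 0 °C
Reagents that add atoms: none
Why: Fluoride cleaves the three aryl silyl ethers (fluoride desilylation), and the acetic acid buffer should keep the medium from becoming basic enough to enolise C3 or open ring C, while the geranyl alkenes are inert.

Compound list
1 | 4,6-dibromoresorcinol | Oc1cc(O)c(Br)cc1Br | starting material
2 | chlorotriisopropylsilane | CC(C)[Si](Cl)(C(C)C)C(C)C | starting material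
3 | 1,5-dibromo-2,4-bis(triisopropylsilyloxy)benzene | Brc1cc(Br)c(O[Si](C(C)C)(C(C)C)C(C)C)cc1O[Si](C(C)C)(C(C)C)C(C)C | intermediate
4 | geranyl bromide, (2E)-1-bromo-3,7-dimethylocta-2,6-diene | CC(C)=CCC/C(C)=C/CBr | starting material
5 | [5-bromo-2,4-bis(triisopropylsilyloxy)phenyl]lithium | [Li]c1cc(Br)c(O[Si](C(C)C)(C(C)C)C(C)C)cc1O[Si](C(C)C)(C(C)C)C(C)C | intermediate
6 | 1-bromo-5-[(2E)-3,7-dimethylocta-2,6-dien-1-yl]-2,4-bis(triisopropylsilyloxy)benzene | CC(C)=CCC/C(C)=C/Cc1cc(Br)c(O[Si](C(C)C)(C(C)C)C(C)C)cc1O[Si](C(C)C)(C(C)C)C(C)C | intermediate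
7 | N,N'-dimethoxy-N,N'-dimethyloxamide | CON(C)C(=O)C(=O)N(C)OC | starting material
8 | {5-[(2E)-3,7-dimethylocta-2,6-dien-1-yl]-2,4-bis(triisopropylsilyloxy)phenyl}lithium | CC(C)=CCC/C(C)=C/Cc1cc([Li])c(O[Si](C(C)C)(C(C)C)C(C)C)cc1O[Si](C(C)C)(C(C)C)C(C)C | intermediate
9 | 2-{5-[(2E)-3,7-dimethylocta-2,6-dien-1-yl]-2,4-bis(triisopropylsilyloxy)phenyl}-N-methoxy-N-methyl-2-oxoacetamide | CC(C)=CCC/C(C)=C/Cc1cc(C(=O)C(=O)N(C)OC)c(O[Si](C(C)C)(C(C)C)C(C)C)cc1O[Si](C(C)C)(C(C)C)C(C)C | intermediate
10 | methyltriphenylphosphonium bromide | C[P+](c1ccccc1)(c1ccccc1)c1ccccc1.[Br-] | starting material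
11 | 2-{5-[(2E)-3,7-dimethylocta-2,6-dien-1-yl]-2,4-bis(triisopropylsilyloxy)phenyl}-N-methoxy-N-methylprop-2-enamide | CC(C)=CCC/C(C)=C/Cc1cc(C(=C)C(=O)N(C)OC)c(O[Si](C(C)C)(C(C)C)C(C)C)cc1O[Si](C(C)C)(C(C)C)C(C)C | intermediate
12 | 4-bromoresorcinol | Oc1ccc(Br)c(O)c1 | starting material
13 | 2-bromo-5-(triisopropylsilyloxy)phenol | Oc1cc(O[Si](C(C)C)(C(C)C)C(C)C)ccc1Br | intermediate
14 | lithium 2-lithio-5-(triisopropylsilyloxy)phenoxide | [Li]Oc1cc(O[Si](C(C)C)(C(C)C)C(C)C)ccc1[Li] | intermediate
15 | 2-{5-[(2E)-3,7-dimethylocta-2,6-dien-1-yl]-2,4-bis(triisopropylsilyloxy)phenyl}-1-[2-hydroxy-4-(triisopropylsilyloxy)phenyl]prop-2-en-1-one | CC(C)=CCC/C(C)=C/Cc1cc(C(=C)C(=O)c2ccc(O[Si](C(C)C)(C(C)C)C(C)C)cc2O)c(O[Si](C(C)C)(C(C)C)C(C)C)cc1O[Si](C(C)C)(C(C)C)C(C)C | intermediate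
16 | racemic 3-{5-[(2E)-3,7-dimethylocta-2,6-dien-1-yl]-2,4-bis(triisopropylsilyloxy)phenyl}-7-(triisopropylsilyloxy)chroman-4-one | CC(C)=CCC/C(C)=C/Cc1cc(C2COc3cc(O[Si](C(C)C)(C(C)C)C(C)C)ccc3C2=O)c(O[Si](C(C)C)(C(C)C)C(C)C)cc1O[Si](C(C)C)(C(C)C)C(C)C | intermediate
17 | (3R,4R)-3-{5-[(2E)-3,7-dimethylocta-2,6-dien-1-yl]-2,4-bis(triisopropylsilyloxy)phenyl}-7-(triisopropylsilyloxy)chroman-4-ol | CC(C)=CCC/C(C)=C/Cc1cc([C@@H]2COc3cc(O[Si](C(C)C)(C(C)C)C(C)C)ccc3[C@@H]2O)c(O[Si](C(C)C)(C(C)C)C(C)C)cc1O[Si](C(C)C)(C(C)C)C(C)C | intermediate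
18 | (3R)-3-{5-[(2E)-3,7-dimethylocta-2,6-dien-1-yl]-2,4-bis(triisopropylsilyloxy)phenyl}-7-(triisopropylsilyloxy)chroman-4-one | CC(C)=CCC/C(C)=C/Cc1cc([C@@H]2COc3cc(O[Si](C(C)C)(C(C)C)C(C)C)ccc3C2=O)c(O[Si](C(C)C)(C(C)C)C(C)C)cc1O[Si](C(C)C)(C(C)C)C(C)C | intermediate
19 | (3R)-3-{5-[(2E)-3,7-dimethylocta-2,6-dien-1-yl]-2,4-dihydroxyphenyl}-7-hydroxychroman-4-one | CC(C)=CCC/C(C)=C/Cc1cc([C@@H]2COc3cc(O)ccc3C2=O)c(O)cc1O | target

Total step count: 9. Longest linear sequence: 8 steps (steps 1–4, then 6–9); step 5 prepares the ring A partner.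

Steps most likely to fail

Step 6. The aryllithium may add in conjugate fashion to the α-aryl acrylamide, or the aggregated dianion may add too slowly to the hindered amide. The fallback sets out from 11 and 13 and comes back at 16. Amide 11 would be reduced with i-Bu2AlH (THF, −78 °C) to 2-[5-geranyl-2,4-bis(triisopropylsilyloxy)phenyl]prop-2-enal F1. Dianion 14, made from 13 as in step 6, would add to the aldehyde carbonyl, where 1,2-addition is strongly preferred, to give the allylic benzylic alcohol 2-{1-hydroxy-2-[5-geranyl-2,4-bis(triisopropylsilyloxy)phenyl]prop-2-en-1-yl}-5-(triisopropylsilyloxy)phenol F2. Oxidation with MnO2 (CH2Cl2, rt) should give hydroxy enone 15, which closes to 16 with Et3N as before.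

Step 7. Racemisation of 16 may be too slow relative to reduction with so bulky an aryl group, giving poor dynamic resolution, or ring C may open to enone 15 under the amine and be lost by reduction. The fallback sets out from 16 and comes back at 18, bypassing 17. Soft enolisation with Me3SiOTf/Et3N (CH2Cl2, 0 °C) would give the silyl enol ether 3-[5-geranyl-2,4-bis(triisopropylsilyloxy)phenyl]-7-(triisopropylsilyloxy)-4-(trimethylsilyloxy)-2H-chromene F3. Catalytic enantioselective protonation (a BINOL-derived N-triflyl thiophosphoramide, phenol as stoichiometric proton source, toluene, rt), a method established for silyl enol ethers of 2-aryl cycloalkanones, would then give 18 directly, the catalyst antipode being chosen for the (R) product.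

Step 9. C3 may partly epimerise through enolisation, or through ring opening and reclosure, as phenoxides build up during desilylation. The fallback sets out from 17 and comes back at 19. The silyl groups would be removed at the alcohol stage, where C3 is not enolisable (Bu4NF, THF, 0 °C), to give (3R,4R)-3-(5-geranyl-2,4-dihydroxyphenyl)chromane-4,7-diol F4. The benzylic, para-oxygenated carbinol would then be oxidised chemoselectively with MnO2 (EtOAc, rt, neutral medium to avoid cyclisation onto the 2'-hydroxyl) to give 19.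

Further compounds
F1 | step 6 | 2-{5-[(2E)-3,7-dimethylocta-2,6-dien-1-yl]-2,4-bis(triisopropylsilyloxy)phenyl}prop-2-enal | CC(C)=CCC/C(C)=C/Cc1cc(C(=C)C=O)c(O[Si](C(C)C)(C(C)C)C(C)C)cc1O[Si](C(C)C)(C(C)C)C(C)C
F2 | step 6 | 2-{1-hydroxy-2-[5-((2E)-3,7-dimethylocta-2,6-dien-1-yl)-2,4-bis(triisopropylsilyloxy)phenyl]prop-2-en-1-yl}-5-(triisopropylsilyloxy)phenol (racemic) | CC(C)=CCC/C(C)=C/Cc1cc(C(=C)C(O)c2ccc(O[Si](C(C)C)(C(C)C)C(C)C)cc2O)c(O[Si](C(C)C)(C(C)C)C(C)C)cc1O[Si](C(C)C)(C(C)C)C(C)C
F3 | step 7 | 3-{5-[(2E)-3,7-dimethylocta-2,6-dien-1-yl]-2,4-bis(triisopropylsilyloxy)phenyl}-7-(triisopropylsilyloxy)-4-(trimethylsilyloxy)-2H-chromene | CC(C)=CCC/C(C)=C/Cc1cc(C2=C(O[Si](C)(C)C)c3ccc(O[Si](C(C)C)(C(C)C)C(C)C)cc3OC2)c(O[Si](C(C)C)(C(C)C)C(C)C)cc1O[Si](C(C)C)(C(C)C)C(C)C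
F4 | step 9 | (3R,4R)-3-{5-[(2E)-3,7-dimethylocta-2,6-dien-1-yl]-2,4-dihydroxyphenyl}chromane-4,7-diol | CC(C)=CCC/C(C)=C/Cc1cc([C@@H]2COc3cc(O)ccc3[C@@H]2O)c(O)cc1O
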